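**Plan**

1. Retrosynthesis: after removal of the helpers (two aryl TIPS ethers, an ester as masked CH2OH, an OMe on C9'), the furofuran is cut at C7'–C8' and O–C7' (Prins-type union). This gives a cis-2-aryl-3-(hydroxymethyl)-2,3-dihydrofuran and the dimethyl acetal of the dihydrobenzofuran aldehyde.
2. The dihydrofuran is cut at C7–C8 and traced to an aryl vinyl oxirane (vinylogous Darzens of O-silyl vanillin with methyl 4-bromocrotonate). The dihydrobenzofuran is cut at C2–C3 (Rh-carbene C–H insertion of an aryldiazoacetate built from 5-bromovanillin).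
3. Enabling feature: in the tetrahydrofuran ring that bears the simple 4-hydroxy-3-methoxyphenyl group, the ArCH–O–CH2 segment is a latent oxirane C–O–C and the two ring-fusion carbons a latent C=C. The electron-rich aryl on the benzylic carbon and the CH2O arm on the neighbouring ring-fusion carbon, carried as an ester, stabilise the two ends of a carbonyl ylide.
4. Forward ring order: oxirane → ring expansion by two carbons to the guaiacyl-bearing dihydrofuran ring; benzofuran five-ring made separately; second tetrahydrofuran ring closed in the union; acetal carbon C9' then reduced to CH2.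
5. Stereochemistry: 7,8-cis from the disrotatory ylide closure, absolute configuration of C7/C8 from a lipase resolution. C8' and C7' are relayed from C8 in the union (cis fusion forced by the tether, aryl endo under kinetic control). C2/C3 of the benzofuran (cis) come from the chiral Rh(II) catalyst.

Key step: step 3

**Remarks before the steps**

- Reading of the target: the SMILES corresponds to (7S,8S,7'S,8'S) with both aryl groups endo on the furofuran (each aryl cis to the neighbouring ring-fusion substituent) and to a 2,3-cis-(2S,3S) dihydrobenzofuran; the route is built for this isomer.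
- Assumption: the (R)-configured catalyst Rh2(R-PTTL)4 is taken to give the (2S,3R)-cis ester 16; if the sense is the reverse, the (S)-catalyst is used.
- Notation: lignan locants are used for the furofuran (C7 = ArCH–O carbon with the simple guaiacyl ring, C8 its ring-fusion neighbour, C9 the CH2O on C8; primed locants for the half that bears the benzofuranyl group). Racemates 6 and 7 are written as both enantiomers divided by a dot. TIPS = triisopropylsilyl.

**Route**

Step 1
Reactants: 1 vanillin
Product: 2 3-methoxy-4-[(triisopropylsilyl)oxy]benzaldehyde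
Conditions: TIPSCl, imidazole, DMF, rt
Reagents that add atoms: chlorotriisopropylsilane, CC(C)[Si](Cl)(C(C)C)C(C)C
Why: Imidazole-promoted O-silylation masks the phenol with a group that should survive strong base, flash thermolysis, hydride and low-temperature Lewis acid and is removed by fluoride at the end.

Step 2
Reactants: 2 3-methoxy-4-[(triisopropylsilyl)oxy]benzaldehyde; 3 methyl (E)-4-bromobut-2-enoate
Product: 4 methyl (2E)-3-[3-{3-methoxy-4-[(triisopropylsilyl)oxy]phenyl}oxiran-2-yl]prop-2-enoate (racemic mixture of cis and trans oxiranes)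
Conditions: LDA, THF, −90 °C (dienolate of 3), then 2, −90 °C → rt
Reagents that add atoms: none
Why: Vinylogous Darzens condensation: the γ-bromo dienolate adds through its γ-carbon to the non-enolizable aldehyde and the alkoxide closes to the oxirane; both oxirane diastereomers are usable because step 3 erases their configuration.

Step 3
Reactants: 4 methyl (2E)-3-[3-aryl-oxiran-2-yl]prop-2-enoate
Product: 6 rac-methyl (2S*,3R*)-2-{3-methoxy-4-[(triisopropylsilyl)oxy]phenyl}-2,3-dihydrofuran-3-carboxylate (2,3-cis), via carbonyl ylide 5 (not isolated)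
Conditions: flash vacuum pyrolysis, ca. 500 °C, ca. 0.04 mbar, cold trap
Reagents that add atoms: none
Why: On flash thermolysis the oxirane C–C bond (ArCH–CH, flanked by the electron-rich aryl donor and the vinylogous ester acceptor) opens in a conrotatory 4-electron electrocyclic reaction to carbonyl ylide 5, which closes by a disrotatory 6-electron 1,5-electrocyclization between the benzylic carbon and the ester-bearing alkene carbon, so that the C–O–C three-ring grows by the two alkene carbons into the 2,3-dihydrofuran. The closest known reaction type is the thermal vinyl oxirane to 2,3-dihydrofuran rearrangement (hetero analogue of the vinylcyclopropane–cyclopentene rearrangement), which is precedented for aryl oxiranyl acrylates. The one ring closed is five-membered and closes pericyclically (1,5-dipolar electrocyclization, formally 5-endo-trig). The two new stereocentres (C2 and C3 of the dihydrofuran, later C7 and C8) are set relative to each other by orbital symmetry: aryl and ester sit on the outside of the U-shaped ylide (exo aryl, E-alkene) and disrotation turns them onto the same face, giving the cis isomer from either oxirane diastereomer; the ylide is planar, so the product is racemic and the absolute configuration is fixed in step 5. The step needs kinetic cis over trans selectivity and C–C over C–O cleavage: the short contact time of flash pyrolysis should prevent re-opening and equilibration to the trans isomer, and the push–pull aryl/ester substitution secures the ylide pathway.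

Step 4
Reactants: 6 rac-methyl cis-2-aryl-2,3-dihydrofuran-3-carboxylate
Product: 7 rac-[(2S*,3S*)-2-{3-methoxy-4-[(triisopropylsilyl)oxy]phenyl}-2,3-dihydrofuran-3-yl]methanol (2,3-cis)
Conditions: DIBAL-H (2.5 equiv), CH2Cl2, −78 °C; Rochelle salt
Reagents that add atoms: none
Why: Low-temperature DIBAL-H reduction takes the ester (the acceptor needed only for step 3) to the primary alcohol without touching the enol ether or epimerizing the allylic α-centre, so the cis relation is kept.

Step 5
Reactants: 7 rac-cis-(2-aryl-2,3-dihydrofuran-3-yl)methanol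
Product: 8 [(2S,3S)-2-{3-methoxy-4-[(triisopropylsilyl)oxy]phenyl}-2,3-dihydrofuran-3-yl]methanol
Conditions: Amano lipase PS (Burkholderia cepacia), vinyl acetate, MTBE, 25 °C, stopped a little beyond half conversion; chromatography on Et3N-deactivated silica
Reagents that add atoms: none
Why: Lipase-catalysed kinetic resolution by enantioselective transesterification: by the empirical size rule for this lipase with primary alcohols that have a carbon stereocentre next to CH2OH, the (2R,3R)-enantiomer should be acylated faster, so the (2S,3S)-alcohol is recovered enantioenriched; this fixes the absolute configuration of C7 and C8.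

Step 6
Reactants: 2 3-methoxy-4-[(triisopropylsilyl)oxy]benzaldehyde
Product: 9 {3-methoxy-4-[(triisopropylsilyl)oxy]phenyl}methanol
Conditions: NaBH4, MeOH, 0 °C
Reagents that add atoms: none
Why: Borohydride reduction of the aldehyde gives the benzylic alcohol; the aryl silyl ether is inert.

Step 7
Reactants: 9 {3-methoxy-4-[(triisopropylsilyl)oxy]phenyl}methanol; 10 5-bromovanillin (3-bromo-4-hydroxy-5-methoxybenzaldehyde)
Product: 11 3-bromo-5-methoxy-4-({3-methoxy-4-[(triisopropylsilyl)oxy]phenyl}methoxy)benzaldehyde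
Conditions: PPh3, DIAD, THF, 0 °C → rt
Reagents that add atoms: none
Why: Mitsunobu etherification of the acidic, hindered phenol with the primary benzylic alcohol proceeds under neutral conditions that keep the silyl ether; no stereocentre is involved.

Step 8
Reactants: 11 3-bromo-5-methoxy-4-(arylmethoxy)benzaldehyde
Product: 12 1-bromo-5-(dimethoxymethyl)-3-methoxy-2-({3-methoxy-4-[(triisopropylsilyl)oxy]phenyl}methoxy)benzene
Conditions: HC(OMe)3, MeOH, PPTS (cat.), rt; Et3N quench
Reagents that add atoms: trimethyl orthoformate, COC(OC)OC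
Why: Acid-catalysed acetalization with orthoformate as water scavenger protects the aldehyde against the zinc enolate and the carbene chemistry and at the same time installs the dimethyl acetal that step 12 needs as oxocarbenium precursor.

Step 9
Reactants: 12 aryl bromide dimethyl acetal; 13 (2-ethoxy-2-oxoethyl)zinc bromide (commercial solution)
Product: 14 ethyl 2-[5-(dimethoxymethyl)-3-methoxy-2-({3-methoxy-4-[(triisopropylsilyl)oxy]phenyl}methoxy)phenyl]acetate
Conditions: Pd(dba)2 (2 mol%), Q-Phos (2 mol%), THF, rt → 50 °C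
Reagents that add atoms: none
Why: Palladium-catalysed cross-coupling of the aryl bromide with a Reformatsky reagent (α-arylation of an ester enolate equivalent under neutral conditions) installs the arylacetate without touching acetal or silyl ether.

Step 10
Reactants: 14 ethyl arylacetate
Product: 15 ethyl 2-diazo-2-[5-(dimethoxymethyl)-3-methoxy-2-({3-methoxy-4-[(triisopropylsilyl)oxy]phenyl}methoxy)phenyl]acetate
Conditions: p-ABSA, DBU, MeCN, 0 °C → rt
Reagents that add atoms: 4-acetamidobenzenesulfonyl azide, CC(=O)Nc1ccc(cc1)S(=O)(=O)N=[N+]=[N-]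
Why: Regitz diazo transfer to the activated arylacetate gives the donor/acceptor aryldiazoacetate.

Step 11
Reactants: 15 ethyl aryldiazoacetate
Product: 16 ethyl (2S,3R)-5-(dimethoxymethyl)-7-methoxy-2-{3-methoxy-4-[(triisopropylsilyl)oxy]phenyl}-2,3-dihydro-1-benzofuran-3-carboxylate (2,3-cis)
Conditions: Rh2(R-PTTL)4 (1 mol%), toluene, −60 °C
Reagents that add atoms: none
Why: Rh(II)-carbene intramolecular 1,5 C–H insertion into the benzylic ether CH2 closes the five-membered ring of the benzofuran; the chiral carboxylate catalyst selects one enantiotopic C–H and the concerted insertion places aryl and ester cis (kinetic product), setting C2 (S) and C3 (R).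

Step 12
Reactants: 8 (2S,3S)-dihydrofuranyl methanol; 16 cis-dihydrobenzofuran dimethyl acetal
Product: 18 ethyl (2S,3R)-7-methoxy-2-{3-methoxy-4-[(triisopropylsilyl)oxy]phenyl}-5-[endo,endo-8-methoxy-6-{3-methoxy-4-[(triisopropylsilyl)oxy]phenyl}-3,7-dioxabicyclo[3.3.0]oct-2-yl]-2,3-dihydro-1-benzofuran-3-carboxylate (furofuranyl methyl acetal; C7, C8, C7' all S, C8' R; OMe on C9'), via mixed methyl acetal 17 (not isolated)
Conditions: TMSOTf (0.3 equiv), 4 Å MS, CH2Cl2, −78 °C; Et3N quench at −78 °C
Reagents that add atoms: none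
Why: Lewis-acid transacetalization gives mixed acetal 17, whose oxocarbenium ion is attacked by the β-carbon of the cyclic enol ether (Prins-type five-ring closure) on the face that carries the tether, which forces the cis ring fusion (C8' set by C8) and, under kinetic control at −78 °C, should place the new aryl group endo (C7') as known for this dihydrofuran–acetal cyclization; the ring oxocarbenium ion left behind is trapped by methanol as the methyl acetal.

Step 13
Reactants: 18 furofuranyl methyl acetal
Product: 19 ethyl (2S,3R)-7-methoxy-2-{3-methoxy-4-[(triisopropylsilyl)oxy]phenyl}-5-[(7S,8S,7'S,8'S)-endo,endo-6-{3-methoxy-4-[(triisopropylsilyl)oxy]phenyl}-3,7-dioxabicyclo[3.3.0]oct-2-yl]-2,3-dihydro-1-benzofuran-3-carboxylate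
Conditions: Et3SiH (3 equiv), BF3·OEt2 (1.5 equiv), CH2Cl2, −78 → −40 °C; aq. NaHCO3
Reagents that add atoms: none
Why: Ionic hydrogenation of the cyclic acetal (ionization and hydride transfer from the silane) turns the acetal carbon C9' into the ring CH2; at low temperature the other stereocentres should stay untouched.

Step 14
Reactants: 19 furofuran ethyl ester
Product: 20 bis-TIPS ether of the target: [(2S,3S)-7-methoxy-2-{3-methoxy-4-[(triisopropylsilyl)oxy]phenyl}-5-[(7S,8S,7'S,8'S)-endo,endo-6-{3-methoxy-4-[(triisopropylsilyl)oxy]phenyl}-3,7-dioxabicyclo[3.3.0]oct-2-yl]-2,3-dihydro-1-benzofuran-3-yl]methanol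
Conditions: DIBAL-H (3 equiv), CH2Cl2, −78 → −20 °C; Rochelle salt
Reagents that add atoms: none
Why: DIBAL-H reduces the ester to the hydroxymethyl group without base, so C3 of the benzofuran is not epimerized and the 2,3-cis relation is kept.

Step 15
Reactants: 20 bis-TIPS ether of the target
Product: 21 CNP0303197.1, 4-[(1S,3aS,4S,6aS)-4-[(2S,3S)-2-(4-hydroxy-3-methoxyphenyl)-3-(hydroxymethyl)-7-methoxy-2,3-dihydro-1-benzofuran-5-yl]tetrahydro-1H,3H-furo[3,4-c]furan-1-yl]-2-methoxyphenol
Conditions: TBAF (2.2 equiv), AcOH (2.2 equiv), THF, 0 °C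
Reagents that add atoms: none
Why: Fluoride cleaves both aryl silyl ethers; buffering with acetic acid keeps the medium near neutral, so the acid-labile endo benzylic ethers and the cis-dihydrobenzofuran should not epimerize.

**Compound list**

1 | vanillin (4-hydroxy-3-methoxybenzaldehyde) | COc1cc(C=O)ccc1O | starting material
2 | 3-methoxy-4-[(triisopropylsilyl)oxy]benzaldehyde | COc1cc(C=O)ccc1O[Si](C(C)C)(C(C)C)C(C)C | intermediate
3 | methyl (E)-4-bromobut-2-enoate | COC(=O)/C=C/CBr | starting material
4 | methyl (2E)-3-[3-{3-methoxy-4-[(triisopropylsilyl)oxy]phenyl}oxiran-2-yl]prop-2-enoate (oxirane cis/trans mixture, racemic) | COC(=O)/C=C/C1OC1c1ccc(O[Si](C(C)C)(C(C)C)C(C)C)c(OC)c1 | intermediate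
5 | carbonyl ylide ArCH=O(+)–CH(−)–CH=CH–CO2Me (Ar = 3-methoxy-4-TIPSO-phenyl) | COC(=O)C=C[CH-][O+]=Cc1ccc(O[Si](C(C)C)(C(C)C)C(C)C)c(OC)c1 | intermediate
6 | rac-methyl (2S*,3R*)-2-{3-methoxy-4-[(triisopropylsilyl)oxy]phenyl}-2,3-dihydrofuran-3-carboxylate (cis) | COc1cc([C@H]2OC=C[C@H]2C(=O)OC)ccc1O[Si](C(C)C)(C(C)C)C(C)C.COc1cc([C@@H]2OC=C[C@@H]2C(=O)OC)ccc1O[Si](C(C)C)(C(C)C)C(C)C | intermediate
7 | rac-[(2S*,3S*)-2-{3-methoxy-4-[(triisopropylsilyl)oxy]phenyl}-2,3-dihydrofuran-3-yl]methanol (cis) | COc1cc([C@H]2OC=C[C@H]2CO)ccc1O[Si](C(C)C)(C(C)C)C(C)C.COc1cc([C@@H]2OC=C[C@@H]2CO)ccc1O[Si](C(C)C)(C(C)C)C(C)C | intermediate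
8 | [(2S,3S)-2-{3-methoxy-4-[(triisopropylsilyl)oxy]phenyl}-2,3-dihydrofuran-3-yl]methanol | COc1cc([C@H]2OC=C[C@H]2CO)ccc1O[Si](C(C)C)(C(C)C)C(C)C | intermediate
9 | {3-methoxy-4-[(triisopropylsilyl)oxy]phenyl}methanol | COc1cc(CO)ccc1O[Si](C(C)C)(C(C)C)C(C)C | intermediate
10 | 5-bromovanillin (3-bromo-4-hydroxy-5-methoxybenzaldehyde) | COc1cc(C=O)cc(Br)c1O | starting material
11 | 3-bromo-5-methoxy-4-({3-methoxy-4-[(triisopropylsilyl)oxy]phenyl}methoxy)benzaldehyde | COc1cc(C=O)cc(Br)c1OCc1ccc(O[Si](C(C)C)(C(C)C)C(C)C)c(OC)c1 | intermediate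
12 | 1-bromo-5-(dimethoxymethyl)-3-methoxy-2-({3-methoxy-4-[(triisopropylsilyl)oxy]phenyl}methoxy)benzene | COC(OC)c1cc(Br)c(OCc2ccc(O[Si](C(C)C)(C(C)C)C(C)C)c(OC)c2)c(OC)c1 | intermediate
13 | (2-ethoxy-2-oxoethyl)zinc bromide | CCOC(=O)C[Zn]Br | starting material
14 | ethyl 2-[5-(dimethoxymethyl)-3-methoxy-2-({3-methoxy-4-[(triisopropylsilyl)oxy]phenyl}methoxy)phenyl]acetate | CCOC(=O)Cc1cc(C(OC)OC)cc(OC)c1OCc1ccc(O[Si](C(C)C)(C(C)C)C(C)C)c(OC)c1 | intermediate
15 | ethyl 2-diazo-2-[5-(dimethoxymethyl)-3-methoxy-2-({3-methoxy-4-[(triisopropylsilyl)oxy]phenyl}methoxy)phenyl]acetate | CCOC(=O)C(=[N+]=[N-])c1cc(C(OC)OC)cc(OC)c1OCc1ccc(O[Si](C(C)C)(C(C)C)C(C)C)c(OC)c1 | intermediate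
16 | ethyl (2S,3R)-5-(dimethoxymethyl)-7-methoxy-2-{3-methoxy-4-[(triisopropylsilyl)oxy]phenyl}-2,3-dihydro-1-benzofuran-3-carboxylate (cis) | COC(OC)c1cc(OC)c2c(c1)[C@@H](C(=O)OCC)[C@@H](c1ccc(O[Si](C(C)C)(C(C)C)C(C)C)c(OC)c1)O2 | intermediate
17 | mixed methyl acetal of 16 with alcohol 8 (8–CH2–O–CH(OMe)–benzofuranyl; acetal carbon not defined) | COc1cc([C@H]2OC=C[C@H]2COC(OC)c2cc(OC)c3c(c2)[C@@H](C(=O)OCC)[C@@H](c2ccc(O[Si](C(C)C)(C(C)C)C(C)C)c(OC)c2)O3)ccc1O[Si](C(C)C)(C(C)C)C(C)C | intermediate
18 | furofuranyl methyl acetal (endo,endo-2,6-diaryl-8-methoxy-3,7-dioxabicyclo[3.3.0]octane; ethyl ester, bis-TIPS ether; anomeric centre not defined) | COc1cc([C@H]2OC(OC)[C@@H]3[C@H]2CO[C@@H]3c2cc(OC)c3c(c2)[C@@H](C(=O)OCC)[C@@H](c2ccc(O[Si](C(C)C)(C(C)C)C(C)C)c(OC)c2)O3)ccc1O[Si](C(C)C)(C(C)C)C(C)C | intermediate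
19 | endo,endo-furofuran ethyl ester, bis-TIPS ether | COc1cc([C@H]2OC[C@@H]3[C@H]2CO[C@@H]3c2cc(OC)c3c(c2)[C@@H](C(=O)OCC)[C@@H](c2ccc(O[Si](C(C)C)(C(C)C)C(C)C)c(OC)c2)O3)ccc1O[Si](C(C)C)(C(C)C)C(C)C | intermediate
20 | bis-TIPS ether of the target | COc1cc([C@H]2OC[C@@H]3[C@H]2CO[C@@H]3c2cc(OC)c3c(c2)[C@@H](CO)[C@@H](c2ccc(O[Si](C(C)C)(C(C)C)C(C)C)c(OC)c2)O3)ccc1O[Si](C(C)C)(C(C)C)C(C)C | intermediate
21 | CNP0303197.1 | COc1cc([C@H]2OC[C@@H]3[C@H]2CO[C@@H]3c2cc(OC)c3c(c2)[C@@H](CO)[C@@H](c2ccc(O)c(OC)c2)O3)ccc1O | target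

**Count and risks**

Total step count: 15. Longest linear sequence: 11 steps (steps 1, 6, 7, 8, 9, 10, 11, 12, 13, 14, 15).

Steps most likely to fail:

1. Step 12. The Lewis acid may ionize the acid-labile benzylic C–O bonds (C2–O of the cis-dihydrobenzofuran in 16, the ArCH–O bond of 8) and so erode the cis and endo configurations, or the closure with the bulky acetal may be slow enough to lose the kinetic endo preference. The fallback changes the order of assembly so that the union uses a simple aryl acetal and the dihydrobenzofuran is built last. It sets out from 8 and 12: these would be united under the conditions of step 12 to the furofuranyl methyl acetal carrying the bromo benzyl-ether arene F1; ionic hydrogenation as in step 13 would give the bromo furofuran F2; Pd-catalysed Reformatsky coupling with 13 would give the furofuran arylacetate F3; diazo transfer would give the furofuran aryldiazoacetate F4; and the Rh2(R-PTTL)4 C–H insertion would close the dihydrobenzofuran and come back to the route at 19.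

2. Step 5. The enzyme may discriminate the enantiomers poorly, because the stereocentre is one carbon away from the reacting hydroxyl group. The fallback is a covalent resolution. It sets out from 7, which would be esterified with (S)-2-methoxy-2-phenylacetic acid (DCC, DMAP, CH2Cl2, 0 °C); the diastereomeric esters would be separated by chromatography or crystallization to give the (2S,3S)-alcohol (S)-O-methylmandelate F5, and reductive cleavage (DIBAL-H, CH2Cl2, −78 °C) would come back to the route at 8.

3. Step 3. The silyl ether may be too involatile or degrade in the hot zone, or the kinetic cis preference may be lost by re-opening of the product to the ylide.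

**Further compounds**

F1 | step 12 | furofuranyl methyl acetal with 3-bromo-5-methoxy-4-({3-methoxy-4-[(triisopropylsilyl)oxy]phenyl}methoxy)phenyl on C7' | COc1cc([C@H]2OC(OC)[C@@H]3[C@H]2CO[C@@H]3c2cc(Br)c(OCc3ccc(O[Si](C(C)C)(C(C)C)C(C)C)c(OC)c3)c(OC)c2)ccc1O[Si](C(C)C)(C(C)C)C(C)C
F2 | step 12 | endo,endo-furofuran with the same bromo benzyl-ether arene on C7' | COc1cc([C@H]2OC[C@@H]3[C@H]2CO[C@@H]3c2cc(Br)c(OCc3ccc(O[Si](C(C)C)(C(C)C)C(C)C)c(OC)c3)c(OC)c2)ccc1O[Si](C(C)C)(C(C)C)C(C)C
F3 | step 12 | furofuran arylacetate (ethyl ester) | COc1cc([C@H]2OC[C@@H]3[C@H]2CO[C@@H]3c2cc(CC(=O)OCC)c(OCc3ccc(O[Si](C(C)C)(C(C)C)C(C)C)c(OC)c3)c(OC)c2)ccc1O[Si](C(C)C)(C(C)C)C(C)C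
F4 | step 12 | furofuran aryldiazoacetate (ethyl ester) | COc1cc([C@H]2OC[C@@H]3[C@H]2CO[C@@H]3c2cc(C(=[N+]=[N-])C(=O)OCC)c(OCc3ccc(O[Si](C(C)C)(C(C)C)C(C)C)c(OC)c3)c(OC)c2)ccc1O[Si](C(C)C)(C(C)C)C(C)C
F5 | step 5 | [(2S,3S)-2-{3-methoxy-4-[(triisopropylsilyl)oxy]phenyl}-2,3-dihydrofuran-3-yl]methyl (S)-2-methoxy-2-phenylacetate | COc1cc([C@H]2OC=C[C@H]2COC(=O)[C@@H](OC)c2ccccc2)ccc1O[Si](C(C)C)(C(C)C)C(C)C
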